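## Structural features

The target 12 is a 2-aryl-3-methyl-2,3-dihydro-1-benzofuran. Benzene ring A is fused through C3a and C7a to a five-membered ring completed by O1, C2 and C3, and it carries a methoxy group at C7 and an (E)-prop-1-enyl chain at C5. C2 bears ring B (3-hydroxy-4,5-dimethoxyphenyl) and C3 bears a methyl group. C2 and C3 are adjacent stereocentres, both S, with ring B and the methyl group trans. The fragile groups are the electron-rich (E)-propenyl styrene unit (acid, electrophiles, oxidants), the free ring B phenol, and the C2–O1 bond, which is benzylic to an oxygenated arene and can ionise under acid. The real difficulty is the absolute configuration at C3, a benzylic carbon carrying only H and CH3 with no neighbouring functional group through which a reagent or auxiliary could act. The trans relation is the thermodynamic one and is the lesser problem. The key step exploits two facts: O1 on ring A can reach C2, and C2 is benzylic to ring B, whose C4' methoxy group is para to it, so a C2=C3 double bond protonated at C3 leaves a cation at C2 that O1 can capture. The C4' methoxy group is flanked by oxygen substituents at C3' and C5' and is twisted out of conjugation, so this cation is only moderately stabilised and a strong acid is needed.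

## Logic of the disconnections

12 to 9 and 10 (through 11). The C5–C(propenyl) bond is cut, and the ring B phenol is taken back to its ester in 11. The propenyl chain would not survive the acid that closes the heterocycle, so it is attached afterwards to a C5 bromide, which is inert to acid. The gain is that the sensitive alkene is absent from the stereochemical step and arrives from a commercial boron reagent. The forward step must keep the E geometry, leave C2 and C3 untouched, and remove the ester under conditions mild enough for the C2–O1 bond; one flask serves for both operations.

9 to 8. The O1–C2 bond is cut. This single cut removes both stereocentres and the heterocycle and leaves an achiral, acyclic alkene phenol, so the stereochemical problem becomes one of catalyst control. The forward step must protonate C3 productively, choose one alkene face, close trans, and outrun any racemic acid-mediated background reaction.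

8 to 7. No bond is cut; only the alkene geometry is adjusted. This allows a non-selective olefination to be used. It demands that the equilibrium favours E and that no strong acid is present, which would close the ring racemically.

7 to 4 and 6. The C2=C3 double bond is cut, the only carbon–carbon link between the two aryl halves. The phosphorus is placed on the ring A half and the carbonyl on the ring B half. The ring B aldehyde is far more electrophilic than a ring A ketone deactivated by its ortho phenoxide, and the ring A benzylic position is easily activated through its ortho hydroxyl group. This saves the reduction and halogenation of the ring B half. The forward step needs a phenoxide ylide that forms without collapsing to an ortho-quinone methide, and an ester in 6 that tolerates the base.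

4 to 3 to 2 to 1. The C–P bond, the carbinol C–H bond and the C5–Br bond are cut in turn. Each is a single reliable functional-group operation on a commercial arene. The only selectivity demand is bromination at C5, where the directing effects of the hydroxyl and acetyl groups reinforce each other.

6 to 5. The ester C–O bond is cut. The acyl group must survive base, iodine and strong acid, temper ring B towards Friedel–Crafts capture of the cation, and slow re-ionisation of the C2–O1 bond in 9. A pivalate meets these demands.

## Other disconnections considered

Alternative 1: The cuts are C3–C3a and O1–C7a, so ring A is joined in one operation to a two-carbon epoxide unit. In the forward sense the aryl iodide A2 and the enantiopure cis-epoxide A3 would combine in a Catellani-type palladium relay: the ortho C–H carbon opens the epoxide at its methyl-bearing carbon and the liberated alkoxide closes on the ipso carbon, giving A1.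
- In its favour: it is convergent, and both stereocentres are relayed stereospecifically from A3 (inversion at the methyl-bearing carbon, retention at the benzylic one). The absolute and relative configuration would rest on an established asymmetric epoxidation of a cis-alkene. On this point it is better than the chosen plan, whose induction is unprecedented.
- Against it here: 1,2-disubstituted epoxides are much poorer partners than terminal ones in this relay. An electron-rich aryl epoxide tends to ionise at the benzylic carbon, which risks the wrong regiochemistry, rearrangement to a ketone and loss of stereochemical integrity. The ester at C5 of A1 must still become an (E)-propenyl group (reduction, oxidation, E-selective olefination), and the acetal on ring B must then be removed with acid in the presence of that alkene.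
- Comparison: in structure the two plans are equal in convergence, each joining a ring A piece to a ring B piece. In mechanism the alternative offers stereospecificity but on a substrate class outside its secure range; the chosen plan offers a simple substrate but an untested induction. In step economy the chosen plan is better after the key step (one flask against four or more operations) and about equal before it.

Alternative 2: The cuts are C3a–C7a and C4–C5, so ring A itself is dismantled. In the forward sense the pyrone A5, carrying the O1–C2–C3 tether and a terminal alkyne, would undergo thermal intramolecular [4+2] cycloaddition and decarboxylative aromatisation to give A4, the silyl ether of the target.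
- In its favour: one catalyst-free step forms the arene and the heterocycle, with the substitution pattern fixed by the tether. The propenyl chain is already present, so only desilylation remains; in length this endgame equals the chosen one, and it is better in that the finished ring system never meets acid. The stereocentres are set beforehand in an acyclic homopropargylic ether by established methods, which is more predictable than the chosen induction.
- Against it here: A5 is far from commercial materials (a 2-pyrone with oxygen at C3, methoxy at C4 and propenyl at C6). The ether link joins a 3-hydroxypyrone to a hindered, easily ionised benzylic carbinol. The cycloaddition sets an unactivated alkyne against an electron-rich pyrone across a three-atom tether, and the temperatures this would need may bring side reactions of the propenyl-substituted diene.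
- Comparison: in structure the alternative builds an aromatic ring that the chosen plan takes intact from a commercial arene, an unnecessary expense. In mechanism it is pericyclic and regiochemically unambiguous, the equal or better of the chosen plan in predictability but doubtful in reactivity. In step economy it is clearly longer.

Alternative 3: The cut is C3–C3a, read as a 1,2-aryl shift. In the forward sense the enantioenriched flavanone A7, treated with a hypervalent iodine diacetate oxidant in acidic orthoformate, would be iodinated next to the carbonyl group; the ring A carbon would then migrate to that carbon, contracting the pyranone to the dihydrobenzofuran ester A6.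
- In its favour: the ring contraction is an established reaction class with a trans preference, so on precedent it is better than the chosen key step. A7 derives from the same two commercial arenes, 1 and 5, so the plans are equal in starting materials.
- Against it here: C3 emerges as a methyl ester, so reduction, activation and hydride displacement are needed next to an aryl bromide, followed by cleavage of the aryl sulfonate and the cross-coupling. The absolute configuration rests on C2 of A7, which must come from an asymmetric oxa-Michael closure and can racemise by ring opening under the strongly acidic, oxidising conditions of the key step itself.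
- Comparison: in structure both plans keep rings A and B intact and form the five-membered ring late. In mechanism the alternative is better precedented but relays chirality from a labile centre, whereas the chosen plan creates both centres in one catalytic event. In step economy the chosen plan is better, one flask after the key step against about five operations.

Key step: step 7

Remark on the structures: in 9, 11 and 12 the descriptors (2S,3S) correspond to ring B and the C3 methyl group being trans, and in 8 the E descriptor places rings A and B on opposite sides of the double bond; the structures used below are consistent with this and need no correction.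

Assumption: the sense of induction of the chiral acid in step 7 cannot be predicted with confidence; the antipode that leads to (2S,3S)-9 is to be identified in a first screen, both antipodes being accessible from (R)- and (S)-BINOL.

## Route

Step 1
Reactants: 1 1-(2-hydroxy-3-methoxyphenyl)ethanone
Product: 2 1-(5-bromo-2-hydroxy-3-methoxyphenyl)ethanone
Conditions: NBS (1.05 equiv), MeCN, 0 °C to rt
Reagents that add atoms: N-bromosuccinimide, O=C1CCC(=O)N1Br
Why: Electrophilic aromatic bromination; the hydroxyl group directs para to itself (both ortho positions are occupied) and the acetyl group directs meta to the same carbon, so C5 is the only strongly activated site.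

Step 2
Reactants: 2 1-(5-bromo-2-hydroxy-3-methoxyphenyl)ethanone
Product: 3 1-(5-bromo-2-hydroxy-3-methoxyphenyl)ethanol (racemic)
Conditions: NaBH4 (1.5 equiv), MeOH, 0 °C; crude product used directly
Reagents that add atoms: none
Why: Borohydride reduction of an aryl ketone, leaving the aryl bromide untouched; the carbinol centre is racemic and irrelevant because it becomes an sp2 carbon in step 5.

Step 3
Reactants: 3 1-(5-bromo-2-hydroxy-3-methoxyphenyl)ethanol (racemic)
Product: 4 [1-(5-bromo-2-hydroxy-3-methoxyphenyl)ethyl]triphenylphosphonium bromide (racemic)
Conditions: PPh3·HBr (1.05 equiv), MeCN, reflux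
Reagents that add atoms: triphenylphosphine hydrobromide, [Br-].c1ccc(cc1)[PH+](c1ccccc1)c1ccccc1
Why: Acid-promoted loss of water from the ortho-hydroxybenzylic alcohol gives an ortho-quinone methide (protonated: a benzylic cation) that triphenylphosphine captures; this is the standard preparation of (2-hydroxybenzyl)phosphonium salts.

Step 4
Reactants: 5 3-hydroxy-4,5-dimethoxybenzaldehyde
Product: 6 5-formyl-2,3-dimethoxyphenyl 2,2-dimethylpropanoate
Conditions: t-BuCOCl (1.2 equiv), Et3N (1.5 equiv), 4-(dimethylamino)pyridine (5 mol %), CH2Cl2, 0 °C to rt
Reagents that add atoms: pivaloyl chloride, CC(C)(C)C(=O)Cl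
Why: O-acylation of a phenol under nucleophilic catalysis; the hindered ester is chosen to resist amide base at low temperature, iodine and strong acid.

Step 5
Reactants: 4 [1-(5-bromo-2-hydroxy-3-methoxyphenyl)ethyl]triphenylphosphonium bromide; 6 5-formyl-2,3-dimethoxyphenyl 2,2-dimethylpropanoate
Product: 7 5-[2-(5-bromo-2-hydroxy-3-methoxyphenyl)prop-1-enyl]-2,3-dimethoxyphenyl 2,2-dimethylpropanoate (mixture of E and Z isomers)
Conditions: 4, LiN(SiMe3)2 (2.1 equiv), THF, −78 to 0 °C; then 6, −78 °C to rt; AcOH (1.1 equiv)
Reagents that add atoms: none
Why: Wittig olefination with a semi-stabilised ylide; the first equivalent of base gives the phenoxide and the second the ylide, which adds to the aldehyde far faster than to the hindered aryl pivalate. The geometry is not controlled here and is corrected in step 6.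

Step 6
Reactants: 7 5-[2-(5-bromo-2-hydroxy-3-methoxyphenyl)prop-1-enyl]-2,3-dimethoxyphenyl 2,2-dimethylpropanoate (E/Z mixture)
Product: 8 5-[(E)-2-(5-bromo-2-hydroxy-3-methoxyphenyl)prop-1-enyl]-2,3-dimethoxyphenyl 2,2-dimethylpropanoate
Conditions: I2 (5 mol %), toluene, 80 °C, visible light; aq. Na2S2O3 wash; crystallisation or chromatography
Reagents that add atoms: none
Why: Iodine-atom-catalysed alkene isomerisation: reversible addition of an iodine atom allows rotation about the C2–C3 bond and leads to the thermodynamic mixture. The E isomer should dominate because it keeps the two aryl rings apart and ring B conjugated with the double bond.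

Step 7
Reactants: 8 5-[(E)-2-(5-bromo-2-hydroxy-3-methoxyphenyl)prop-1-enyl]-2,3-dimethoxyphenyl 2,2-dimethylpropanoate
Product: 9 5-[(2S,3S)-5-bromo-7-methoxy-3-methyl-2,3-dihydro-1-benzofuran-2-yl]-2,3-dimethoxyphenyl 2,2-dimethylpropanoate
Conditions: one antipode of a confined IDPi acid (imidodiphosphorimidate from two 3,3'-bis[3,5-bis(trifluoromethyl)phenyl]-BINOL phosphorus units bridged by N–H, each phosphorus carrying =N–SO2CF3; 5 mol %), cyclohexane/CHCl3, 0.02 M, 4 Å molecular sieves, −20 °C to rt; Et3N quench
Reagents that add atoms: none
Why: Proposed new method: the confined acid transfers its proton to C3 of the C2=C3 double bond inside the chiral counter-anion pocket, and the resulting contact ion pair has its positive charge at C2, where ring B with its C4' methoxy group para to the benzylic carbon delocalises it; O1 of the ring A phenol, hydrogen-bonded to the anion, then bonds to C2 and returns a proton to the catalyst. The closest known reaction types are the imidodiphosphorimidate-catalysed intramolecular hydroalkoxylation of alkenols and the racemic acid-promoted cyclisation of 2-hydroxystilbenes to 2-aryl-2,3-dihydrobenzofurans, and the step combines the two. The dihydrofuran ring closes in a formally 5-endo-trig mode, acceptable because it is the capture of a developed benzylic cation and not an attack on an intact alkene. C3 is set by which face of the trisubstituted alkene receives the proton, which the chiral anion must dictate; C2 is set in the ring closure, with ring B taking the face opposite the C3 methyl group, and reversible ionisation of the C2–O1 bond would correct any cis isomer to the more stable trans one without touching C3. The step needs protonation at C3 to be the productive event: protonation at C2 gives a ring-A-stabilised tertiary cation at C3 that has no ring closure open to it and can only lose a proton again, so material is funnelled through the C2 cation. The bromide at C5 keeps the acid-labile propenyl chain out of this step, the pivalate lowers the nucleophilicity of ring B towards Friedel–Crafts capture of the cation, and high dilution in a non-polar medium suppresses intermolecular capture.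

Step 8
Reactants: 9 5-[(2S,3S)-5-bromo-7-methoxy-3-methyl-2,3-dihydro-1-benzofuran-2-yl]-2,3-dimethoxyphenyl 2,2-dimethylpropanoate; 10 4,4,5,5-tetramethyl-2-[(E)-prop-1-enyl]-1,3,2-dioxaborolane
Product: 12 5-[(2S,3S)-7-methoxy-3-methyl-5-[(E)-prop-1-enyl]-2,3-dihydro-1-benzofuran-2-yl]-2,3-dimethoxyphenol, via propenyl pivalate 11 (not isolated)
Conditions: Pd(OAc)2 (3 mol %), SPhos (6 mol %), K3PO4 (3 equiv), 10 (1.5 equiv), 1,4-dioxane/H2O, 80 °C; then MeOH, aq. NaOH (4 equiv), 40 °C; dilute HCl to pH 6 at 0 °C
Reagents that add atoms: (E)-prop-1-enylboronic acid pinacol ester (compound 10), C/C=C/B1OC(C)(C)C(C)(C)O1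
Why: Suzuki–Miyaura coupling of the electron-rich aryl bromide with an alkenyl boronate proceeds with retention of the E geometry and does not touch C2 or C3. Saponification of the aryl pivalate in the same flask then frees the ring B phenol and gives the target 12; neither stereocentre is acidic enough to epimerise under these conditions.

## Compound list

1 | 1-(2-hydroxy-3-methoxyphenyl)ethanone | CC(=O)c1cccc(OC)c1O | starting material
2 | 1-(5-bromo-2-hydroxy-3-methoxyphenyl)ethanone | CC(=O)c1cc(Br)cc(OC)c1O | intermediate
3 | 1-(5-bromo-2-hydroxy-3-methoxyphenyl)ethanol (racemic) | CC(O)c1cc(Br)cc(OC)c1O | intermediate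
4 | [1-(5-bromo-2-hydroxy-3-methoxyphenyl)ethyl]triphenylphosphonium bromide (racemic) | CC(c1cc(Br)cc(OC)c1O)[P+](c1ccccc1)(c1ccccc1)c1ccccc1.[Br-] | intermediate
5 | 3-hydroxy-4,5-dimethoxybenzaldehyde | O=Cc1cc(O)c(OC)c(OC)c1 | starting material
6 | 5-formyl-2,3-dimethoxyphenyl 2,2-dimethylpropanoate | O=Cc1cc(OC(=O)C(C)(C)C)c(OC)c(OC)c1 | intermediate
7 | 5-[2-(5-bromo-2-hydroxy-3-methoxyphenyl)prop-1-enyl]-2,3-dimethoxyphenyl 2,2-dimethylpropanoate (E/Z mixture) | CC(=Cc1cc(OC(=O)C(C)(C)C)c(OC)c(OC)c1)c1cc(Br)cc(OC)c1O | intermediate
8 | 5-[(E)-2-(5-bromo-2-hydroxy-3-methoxyphenyl)prop-1-enyl]-2,3-dimethoxyphenyl 2,2-dimethylpropanoate | C/C(=C\c1cc(OC(=O)C(C)(C)C)c(OC)c(OC)c1)c1cc(Br)cc(OC)c1O | intermediate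
9 | 5-[(2S,3S)-5-bromo-7-methoxy-3-methyl-2,3-dihydro-1-benzofuran-2-yl]-2,3-dimethoxyphenyl 2,2-dimethylpropanoate | Brc1cc(OC)c2c(c1)[C@H](C)[C@@H](c1cc(OC(=O)C(C)(C)C)c(OC)c(OC)c1)O2 | intermediate
10 | 4,4,5,5-tetramethyl-2-[(E)-prop-1-enyl]-1,3,2-dioxaborolane | C/C=C/B1OC(C)(C)C(C)(C)O1 | starting material
11 | 5-[(2S,3S)-7-methoxy-3-methyl-5-[(E)-prop-1-enyl]-2,3-dihydro-1-benzofuran-2-yl]-2,3-dimethoxyphenyl 2,2-dimethylpropanoate | C/C=C/c1cc(OC)c2c(c1)[C@H](C)[C@@H](c1cc(OC(=O)C(C)(C)C)c(OC)c(OC)c1)O2 | intermediate
12 | 5-[(2S,3S)-7-methoxy-3-methyl-5-[(E)-prop-1-enyl]-2,3-dihydro-1-benzofuran-2-yl]-2,3-dimethoxyphenol | C/C=C/c1cc(OC)c2c(c1)[C@H](C)[C@@H](c1cc(O)c(OC)c(OC)c1)O2 | target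

## Step count and least certain steps

Total steps: 8 (step 8 runs two operations in one flask). Longest linear sequence: 7 steps (1, 2, 3, 5, 6, 7, 8); step 4 is a one-step branch.

Step 7 (key step, proposed new method). The most likely failure is poor facial selectivity in the proton transfer. The competing protonation at C2 can scramble the alkene (E to Z, and to the 1,1-disubstituted isomer) faster than the ring closes, so C3 would be protonated in more than one substrate geometry. The weakened donation of the flanked C4' methoxy group and the pivalate may make the C2 cation slow to form. Re-ionisation of the C2–O1 bond in the product, followed by loss of the C3 proton, would erode the enantiomeric purity. Intermolecular Friedel–Crafts capture of the cation is a further loss channel.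
Fallback, from 8 back to 9: ring closure with an achiral strong acid (CF3SO3H, 5 mol %, CH2Cl2, 0 °C), a known reaction type, should give the racemic trans compound, in which 9 is accompanied by its mirror image, 5-[(2R,3R)-5-bromo-7-methoxy-3-methyl-2,3-dihydro-1-benzofuran-2-yl]-2,3-dimethoxyphenyl 2,2-dimethylpropanoate F1. Preparative chromatography on a chiral stationary phase (supercritical CO2/MeOH) would then separate 9 from F1.

Step 6. The most likely failure is incomplete enrichment, because the equilibrium between the two trisubstituted isomers may not lie far on the E side. In addition, adventitious hydrogen iodide could start racemic ring closure of the free phenol; any neutral cyclised material must be removed before step 7, since it would dilute the enantiomeric purity of 9.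
Fallback, from 3 and 6 back to 8, bypassing 7: heating 3 with Ph2P(O)H in toluene should add the P–H bond to the ortho-quinone methide formed by loss of water, giving 4-bromo-2-[1-(diphenylphosphoryl)ethyl]-6-methoxyphenol F2. Double deprotonation with LiN(i-Pr)2 (2.1 equiv, THF, −78 °C) and addition to 6 (Horner–Wittig addition) should give two separable β-hydroxy phosphine oxides. The one needed has ring A eclipsing the carbinol hydrogen when P and O are syn-periplanar: 5-[(1R*,2R*)-2-(5-bromo-2-hydroxy-3-methoxyphenyl)-2-(diphenylphosphoryl)-1-hydroxypropyl]-2,3-dimethoxyphenyl 2,2-dimethylpropanoate F3. It is isolated and treated with NaH in DMF at 0 °C to rt; stereospecific syn-elimination of diphenylphosphinate should then give 8 as a single geometric isomer.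

Step 5. The most likely failure is collapse of the phenoxide–phosphonium species to an ortho-quinone methide with loss of triphenylphosphine before the ylide forms. Transfer of the pivaloyl group to the ring A phenoxide and slow addition of the hindered ylide are lesser risks.
Fallback, from 4 back to 7: the phenol is masked first (t-BuMe2SiCl, imidazole, DMF) to give [1-(5-bromo-2-{[tert-butyl(dimethyl)silyl]oxy}-3-methoxyphenyl)ethyl]triphenylphosphonium bromide F4. The ylide from F4 and one equivalent of NaN(SiMe3)2 (THF, −78 °C) then reacts with 6 in an ordinary Wittig reaction to give 5-[2-(5-bromo-2-{[tert-butyl(dimethyl)silyl]oxy}-3-methoxyphenyl)prop-1-enyl]-2,3-dimethoxyphenyl 2,2-dimethylpropanoate F5 (E/Z mixture). Desilylation with Bu4NF buffered with AcOH (THF, 0 °C) returns 7.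

## Further compounds

F1 | step 7 | 5-[(2R,3R)-5-bromo-7-methoxy-3-methyl-2,3-dihydro-1-benzofuran-2-yl]-2,3-dimethoxyphenyl 2,2-dimethylpropanoate | Brc1cc(OC)c2c(c1)[C@@H](C)[C@H](c1cc(OC(=O)C(C)(C)C)c(OC)c(OC)c1)O2
F2 | step 6 | 4-bromo-2-[1-(diphenylphosphoryl)ethyl]-6-methoxyphenol (racemic) | CC(c1cc(Br)cc(OC)c1O)P(=O)(c1ccccc1)c1ccccc1
F3 | step 6 | 5-[(1R*,2R*)-2-(5-bromo-2-hydroxy-3-methoxyphenyl)-2-(diphenylphosphoryl)-1-hydroxypropyl]-2,3-dimethoxyphenyl 2,2-dimethylpropanoate (racemic, relative configuration shown) | C[C@](c1cc(Br)cc(OC)c1O)(P(=O)(c1ccccc1)c1ccccc1)[C@H](O)c1cc(OC(=O)C(C)(C)C)c(OC)c(OC)c1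
F4 | step 5 | [1-(5-bromo-2-{[tert-butyl(dimethyl)silyl]oxy}-3-methoxyphenyl)ethyl]triphenylphosphonium bromide (racemic) | CC(c1cc(Br)cc(OC)c1O[Si](C)(C)C(C)(C)C)[P+](c1ccccc1)(c1ccccc1)c1ccccc1.[Br-]
F5 | step 5 | 5-[2-(5-bromo-2-{[tert-butyl(dimethyl)silyl]oxy}-3-methoxyphenyl)prop-1-enyl]-2,3-dimethoxyphenyl 2,2-dimethylpropanoate (E/Z mixture) | CC(=Cc1cc(OC(=O)C(C)(C)C)c(OC)c(OC)c1)c1cc(Br)cc(OC)c1O[Si](C)(C)C(C)(C)C
A1 | alternative 1 | methyl (2S,3S)-7-methoxy-2-[3-(methoxymethoxy)-4,5-dimethoxyphenyl]-3-methyl-2,3-dihydro-1-benzofuran-5-carboxylate | COC(=O)c1cc(OC)c2c(c1)[C@H](C)[C@@H](c1cc(OCOC)c(OC)c(OC)c1)O2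
A2 | alternative 1 | methyl 4-iodo-3-methoxybenzoate | COC(=O)c1ccc(I)c(OC)c1
A3 | alternative 1 | (2R,3S)-2-[3-(methoxymethoxy)-4,5-dimethoxyphenyl]-3-methyloxirane (cis) | C[C@@H]1O[C@@H]1c1cc(OCOC)c(OC)c(OC)c1
A4 | alternative 2 | tert-butyl-[5-[(2S,3S)-7-methoxy-3-methyl-5-[(E)-prop-1-enyl]-2,3-dihydro-1-benzofuran-2-yl]-2,3-dimethoxyphenoxy]dimethylsilane | C/C=C/c1cc(OC)c2c(c1)[C@H](C)[C@@H](c1cc(O[Si](C)(C)C(C)(C)C)c(OC)c(OC)c1)O2
A5 | alternative 2 | 3-{[(1S,2S)-1-(3-{[tert-butyl(dimethyl)silyl]oxy}-4,5-dimethoxyphenyl)-2-methylbut-3-yn-1-yl]oxy}-4-methoxy-6-[(E)-prop-1-enyl]-2H-pyran-2-one | C/C=C/C1=CC(OC)=C(O[C@H](c2cc(O[Si](C)(C)C(C)(C)C)c(OC)c(OC)c2)[C@@H](C)C#C)C(=O)O1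
A6 | alternative 3 | methyl (2S,3S)-5-bromo-7-methoxy-2-[4,5-dimethoxy-3-(methylsulfonyloxy)phenyl]-2,3-dihydro-1-benzofuran-3-carboxylate | Brc1cc(OC)c2c(c1)[C@H](C(=O)OC)[C@@H](c1cc(OS(C)(=O)=O)c(OC)c(OC)c1)O2
A7 | alternative 3 | 5-[(2S)-6-bromo-8-methoxy-4-oxo-3,4-dihydro-2H-chromen-2-yl]-2,3-dimethoxyphenyl methanesulfonate | O=C1C[C@@H](c2cc(OS(C)(=O)=O)c(OC)c(OC)c2)Oc2c(OC)cc(Br)cc21
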